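## Structural features

The target is a 2,3-dihydrobenzofuran: benzene ring A is fused to a five-membered ring made of O1, C2, C3, C3a and C7a. C2 carries the 3,4-dimethoxyphenyl ring B and C3 a hydroxymethyl group; these two adjacent stereocentres are trans, (2R,3S), and are the only ones. Ring A carries a free phenol at C7, next to the ring oxygen on C7a, and an (E)-propenoic acid at C5, para to O1. Several points are fragile: the O1–C2 bond is a para-alkoxybenzylic aryl ether that acids and Lewis acids can ionise, the C2–H bond can be dehydrogenated to the benzofuran, the cinnamic double bond excludes late hydrogenolysis, and the C7 phenol is an oxidisable catechol monoether. The real difficulty is threefold: fixing C3 absolutely at a carbon that becomes enolisable in any lactone precursor, setting C2 trans to it, and telling apart the two neighbouring ring A oxygens while ring B keeps both methyl ethers. The key step uses the fact that C2 is a benzylic carbon para to the 4-methoxy group of ring B and lies five atoms from the phenolic oxygen on C7a of ring A, so that oxidation of its C–H bond gives a cation that O1 captures to close the heterocycle.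

## Logic of the disconnections

16 to 15: no skeletal bond is cut; the acid O–H is exchanged for O–CH3. The acid travels as a neutral ester through the palladium, DDQ and BCl3 steps. The forward hydrolysis must leave the E alkene and both stereocentres alone, which is reasonable because neither centre is alpha to a carbonyl.

15 to 14: the O7–CH2Ph bond is cut. While the ring is closed only one of the two neighbouring ring A oxygens may be free, and O7 needs a group that cannot migrate to O1 (an ether, not a silyl or acyl group) and that survives aqueous base, TFA, borane, palladium and DDQ. The forward step must remove it without hydrogen (alkene) and without ionising O1–C2.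

14 to 13: the O1–C2 bond is cut. C2 is benzylic and para to a methoxy group, so it can be carried as a plain CH2 and oxidised last; the cut removes the ring and the C2 stereocentre together and leaves an open chain with one stereocentre. The forward step must pick this C–H bond among several and close trans.

13 to 11 and 12: the C5–vinyl bond is cut. The acrylate would not survive hydrogenation or borane, and it is wanted on ring A before the oxidation because it makes that ring the poorer donor. The forward step is a Heck coupling on an unprotected bromophenol and must give the E alkene.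

11 to 10: CH2OH is traced back to CO2H. The carboxyl group is the handle that directs the hydrogenation catalyst in the step before. The forward reduction must spare the aryl bromide and must not enolise the stereocentre.

10 to 9: the stereocentre is removed by introducing the C-alpha=C-beta double bond. The centre is deliberately set on the ring-opened acid and not in the lactone 8: a 3-monosubstituted benzofuran-2(3H)-one has a C–H flanked by an aryl ring and an aryl ester carbonyl and would not hold its configuration through a basic hydride opening. The forward step must select one face of an alkene of defined E geometry.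

9 to 6 and 7 (through 8): the C-alpha=C-beta bond is cut in the aldol sense and O1 is reconnected to the carboxyl carbon. The lactone makes the CH2 acidic enough to condense and ties up O1, which differentiates it from O7. The forward step must condense E-selectively and open the ring without isomerising the alkene.

6 to 4 (through 5): the lactone C–O bond is cut and a hydroxyl is put back on the benzylic carbon. A phenol and a two-carbon aldehyde-level electrophile give a mandelic acid, not an arylacetic acid, so a deoxygenation is unavoidable. It must be selective for the benzylic C–OH and spare the aryl bromide and the benzyl ether.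

4 to 2 and 3: the aryl–C-alpha bond is cut. Both carbons of the future C3/CH2OH unit come from 3. The forward step must attack ortho to the phenoxide, which the para bromine enforces.

2 to 1: the C–Br bond is cut. Bromine is blocking group and Heck handle in one. The forward bromination must go para to the free hydroxyl.

## Other disconnections considered

Alternative 1: The product of the key step would be methyl (2R,3S)-3-(benzyloxymethyl)-7-bromo-2-(3,4-dimethoxyphenyl)-2,3-dihydrobenzofuran-5-carboxylate A1.
- Cut: through ring A at C3a–C4 and C7–C7a. This leads back to (4S,5R)-4-[(benzyloxy)methyl]-5-(3,4-dimethoxyphenyl)dihydrofuran-2(3H)-one A2, used as its silyl ketene acetal tert-butyl{[(4S,5R)-4-[(benzyloxy)methyl]-5-(3,4-dimethoxyphenyl)-4,5-dihydrofuran-2-yl]oxy}dimethylsilane A3, and to methyl 3-bromocoumalate A4.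
- Forward step: an inverse-demand Diels–Alder reaction. The nucleophilic carbon of A3 bonds to pyrone C6 and the acetal carbon to pyrone C3; the bridged adduct loses CO2 and then silanol, which aromatises ring A.
- In favour: both stereocentres are made beforehand on A2 and are not touched; the polarisation of A4 fixes the regiochemistry; no oxidant meets an electron-rich phenol.
- Against: A1 still needs C7–Br turned into OH and the C5 ester turned into an acrylic acid, each taking more than one step. The CH2OBn group meets the same debenzylation problem next to a cinnamate, and enantiopure trans A2 needs its own sequence.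
- Comparison: the alternative builds the carbocycle and sets no stereocentre, where the chosen plan builds the heterocycle and C2. It is pericyclic and redox-neutral where the chosen plan is an oxidative hydride abstraction. It would be clearly longer.
- Equal or better: it is better in chemoselectivity, because no competition between phenol oxidation and C–H oxidation can arise. The two plans are equal in the security of the trans arrangement.

Alternative 2: The product of the key step would be (2R,3S)-3-[(tert-butyldimethylsilyloxy)methyl]-2-(3,4-dimethoxyphenyl)-2,3-dihydrobenzofuran-7-ol A5.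
- Cut: the aryl–oxygen bond O1–C7a and the C7–OH bond, leading back to (1R,2S)-2-(3-bromo-2-fluorophenyl)-3-[(tert-butyldimethylsilyl)oxy]-1-(3,4-dimethoxyphenyl)propan-1-ol A6.
- Forward step: iPrMgCl·LiCl would deprotonate the carbinol and exchange the bromide. On warming, loss of fluoride opens an aryne across C7–C7a; the magnesium alkoxide adds at C7a and closes the ring; the carbanion left at C7 is borylated with B(OMe)3 and oxidised with H2O2.
- In favour: the carbinol C–O bond is never broken, so the configuration of A6 passes unchanged into C2. One operation installs both ring A oxygens already differentiated, and no oxidant touches either ring.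
- Against: A5 has no carbon at C5. The acrylate would have to be added by halogenation para to O1 against the directing effect of the free C7 hydroxyl (which points to C4 and C6), so masking, halogenation, Heck coupling and unmasking follow. A6 itself needs an enantio- and syn-selective aldol-type construction, and the aryne step is sensitive to proton sources.
- Comparison: the same ring is closed through its other C–O bond, and two centres are conserved rather than one being set. The mechanism is polar and organometallic rather than oxidative. The sequence after the key step would be about five steps against two.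
- Equal or better: it is better in stereochemical certainty at C2, which is stereospecific there and substrate-controlled in the chosen plan.

Alternative 3: The product of the key step would be methyl (2R,3R)-trans-5-bromo-2-(3,4-dimethoxyphenyl)-7-(methoxymethoxy)-2,3-dihydrobenzofuran-3-carboxylate A7.
- Cut: the C2–C3 bond, leading back to methyl 2-[5-bromo-2-[(3,4-dimethoxybenzyl)oxy]-3-(methoxymethoxy)phenyl]-2-diazoacetate A8.
- Forward step: Rh2(S-PTTL)4 would convert A8 into a rhodium carbene that inserts into a benzylic C–H bond of the veratryl ether (1,5-insertion) to give the cis ester; NaOMe in the same flask would then epimerise C3 to the trans ester A7.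
- In favour: ring formation and absolute stereocontrol come from one catalytic step. The arylacetate core of A8 is at the oxidation level of compound 5, so the early steps could be shared, and the C5 bromide is ready for the Heck coupling.
- Against: diazo transfer and diazo handling are needed. The carbene can be diverted by ring B (Buchner-type addition) or by the ether oxygen (ylide formation and Stevens shift). The epimerisation runs alpha to an ester whose beta substituent is the phenoxide O1, so retro-oxa-Michael ring opening could scramble C2. Ester reduction, Heck coupling, acetal removal and saponification would still follow.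
- Comparison: a C–C bond and two stereocentres are formed where the chosen plan forms a C–O bond and one centre. The mechanism is metal-carbene insertion rather than hydride abstraction and cation capture. The step count would be about equal.
- Equal or better: it is equal in step economy. It is better in that the ring-forming step is itself enantioselective, and in that a methoxymethyl ether comes off with dilute acid, more gently than a Lewis-acid debenzylation.
- Why the chosen plan is kept: it needs no diazo compound, and its trans relation is favoured both kinetically and thermodynamically without a base epimerisation.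

Key step: step 8

Assumptions and remarks on the chemistry:
- The enantiomer of the iridium catalyst in step 5 that delivers the (S)-acid 10 is fixed in a first screen on this substrate.
- Check of the key-step pair: the single centre of 13 is S and maps onto C3 = S of 14 (only the CIP ranking of the neighbours changes, not the geometry); C2 = R; (2R,3S) is the trans isomer. No correction to these two structures is needed, and 13 is kept unchanged in constitution.
- Two points were changed relative to a plan that hydrogenates the benzylidene lactone 8 directly. First, glyoxylic acid adds to a phenol as a mandelic acid, so a deoxygenation (step 3) is required before the lactone exists. Second, C3 is not created in a lactone, for the reason given under 10 to 9; the lactone is opened first, the centre is set on the carboxylate and the acid is then reduced with borane.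
- Glyoxylic acid 3 is used as its monohydrate.

## Steps

Step 1
Reactants: 1 2-(benzyloxy)phenol
Product: 2 2-(benzyloxy)-4-bromophenol
Conditions: NBS (1.0 equiv), MeCN, 0 °C to rt
Reagents that add atoms: N-bromosuccinimide, O=C1CCC(=O)N1Br
Why: Electrophilic aromatic bromination; the free hydroxyl is the stronger activator and its para position is open, so bromine should enter at C4, where it blocks that position for step 2 and later serves as the Heck handle.

Step 2
Reactants: 2 2-(benzyloxy)-4-bromophenol; 3 glyoxylic acid
Product: 4 2-[3-(benzyloxy)-5-bromo-2-hydroxyphenyl]-2-hydroxyacetic acid (racemic)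
Conditions: NaOH (2.5 equiv), H2O/1,4-dioxane, 35 °C; then HCl (aq), 0 °C, pH 2
Reagents that add atoms: none
Why: Hydroxyalkylation of a phenolate by glyoxylate (an aromatic substitution of the Friedel–Crafts type); with the para position brominated, the only carbon ortho to the phenoxide oxygen is C6, and the racemic carbinol centre is removed in step 3.

Step 3
Reactants: 4 2-[3-(benzyloxy)-5-bromo-2-hydroxyphenyl]-2-hydroxyacetic acid
Product: 6 7-(benzyloxy)-5-bromobenzofuran-2(3H)-one, via arylacetic acid 5 (not isolated)
Conditions: Et3SiH (3 equiv), TFA/CH2Cl2 (1:2), 0 °C to rt; then TsOH·H2O (5 mol%), toluene, reflux, azeotropic removal of water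
Reagents that add atoms: none
Why: Ionic hydrogenation: acid ionises the benzylic alcohol to a cation stabilised by the ortho hydroxyl (a protonated ortho-quinone methide), which the silane reduces. Acid-catalysed lactonisation of the 2-hydroxyarylacetic acid then closes the five-membered aryl lactone; the aryl bromide and the benzyl ether should not react with the silane.

Step 4
Reactants: 6 7-(benzyloxy)-5-bromobenzofuran-2(3H)-one; 7 3,4-dimethoxybenzaldehyde
Product: 9 (E)-2-[3-(benzyloxy)-5-bromo-2-hydroxyphenyl]-3-(3,4-dimethoxyphenyl)acrylic acid, via benzylidene lactone 8 (not isolated)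
Conditions: Ac2O, Et3N, 90 °C; concentrate; then NaOH (2 M aq), THF, 0 °C to rt; then HCl (1 M aq) to pH 3–4
Reagents that add atoms: sodium hydroxide, [Na+].[OH-]
Why: A Perkin-type (Knoevenagel) condensation at the doubly activated lactone methylene should give the E benzylidene lactone with ring B anti to the carbonyl. Hydroxide then opens the aryl ester without touching the double bond, so the E 2,3-diarylacrylic acid results and any Z isomer can be removed by crystallisation.

Step 5
Reactants: 9 (E)-2-[3-(benzyloxy)-5-bromo-2-hydroxyphenyl]-3-(3,4-dimethoxyphenyl)acrylic acid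
Product: 10 (2S)-2-[3-(benzyloxy)-5-bromo-2-hydroxyphenyl]-3-(3,4-dimethoxyphenyl)propanoic acid
Conditions: [Ir(cod)(SIPHOX)]BArF (1 mol%, enantiomer that gives the (S)-acid 10; SIPHOX = 7-diarylphosphino-7'-oxazolinyl-1,1'-spirobiindane with spiro axis and oxazoline centre of like configuration, BArF = B[3,5-(CF3)2C6H3]4), H2 (6 atm), Et3N (1 equiv), MeOH, 25–45 °C
Reagents that add atoms: none
Why: Carboxylate-directed asymmetric hydrogenation of an alpha-aryl cinnamic acid with a chiral iridium phosphine–oxazoline catalyst; the carboxylate binds the metal and hydrogen is delivered to one face of the E alkene, which sets the stereocentre (S), the future C3. The product is a carboxylate salt with no readily enolised C–H, and homogeneous iridium hydrides should leave the aryl bromide and the benzyl ether alone.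

Step 6
Reactants: 10 (2S)-2-[3-(benzyloxy)-5-bromo-2-hydroxyphenyl]-3-(3,4-dimethoxyphenyl)propanoic acid
Product: 11 2-(benzyloxy)-4-bromo-6-[(2S)-1-(3,4-dimethoxyphenyl)-3-hydroxypropan-2-yl]phenol
Conditions: BH3·SMe2 (4 equiv), THF, 0 °C to rt; then MeOH
Reagents that add atoms: none
Why: Chemoselective borane reduction of a carboxylic acid through its acyloxyborane; no enolate is formed, so the stereocentre is kept. The phenol is only borylated and is freed again on methanolysis.

Step 7
Reactants: 11 2-(benzyloxy)-4-bromo-6-[(2S)-1-(3,4-dimethoxyphenyl)-3-hydroxypropan-2-yl]phenol; 12 methyl acrylate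
Product: 13 methyl (E)-3-{3-(benzyloxy)-5-[(2S)-1-(3,4-dimethoxyphenyl)-3-hydroxypropan-2-yl]-4-hydroxyphenyl}acrylate
Conditions: Pd(OAc)2 (5 mol%), P(o-tol)3 (15 mol%), Et3N (3 equiv), methyl acrylate (3 equiv), MeCN, 85 °C
Reagents that add atoms: none
Why: Mizoroki–Heck reaction: oxidative addition of the aryl bromide to zerovalent palladium, syn insertion of the acrylate and syn beta-hydride elimination should give the E cinnamate. The tertiary amine does not deprotonate the hindered phenol or the alcohol enough for conjugate addition to compete.

Step 8
Reactants: 13 methyl (E)-3-{3-(benzyloxy)-5-[(2S)-1-(3,4-dimethoxyphenyl)-3-hydroxypropan-2-yl]-4-hydroxyphenyl}acrylate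
Product: 14 methyl (E)-3-[(2R,3S)-7-(benzyloxy)-2-(3,4-dimethoxyphenyl)-3-(hydroxymethyl)-2,3-dihydrobenzofuran-5-yl]acrylate
Conditions: DDQ (1.05 equiv), CH2Cl2 (dry), 4 Å MS, 0 °C to rt; then NaHCO3 (aq)
Reagents that add atoms: none
Why: DDQ forms a charge-transfer complex with the dimethoxy ring B and takes a hydride from the adjacent CH2, leaving a benzylic cation best described as a para-quinone-methide oxocarbenium ion held by the 4-methoxy group and paired with the hydroquinone anion of DDQ. The ring A phenol oxygen, five atoms away, adds to this sp2 carbon and its proton passes to the hydroquinone anion. The closest known reaction type is the DDQ-mediated oxidative cyclisation of methoxy-substituted alkylarenes that carry a tethered hydroxyl, as in the closure of 2-hydroxyphenyl-substituted 1,3-diarylpropanes to flavans and of arylethyl alcohols to isochromans. The ring closes in the 5-exo-trig mode, O1 attacking C2 while the C2=C(aryl) bond of the cation lies outside the new ring. The new C2 centre is controlled by the C3 centre of 13: in the envelope-like transition state ring B takes the side away from CH2OH, and because the reduced quinone is acidic enough to reopen a cis ether through the same cation, kinetic and thermodynamic preference both lead to the trans (2R,3S) product. The step needs site selectivity (the C2 methylene over the C3 methine and the OCH2Ph group), chemoselectivity (C–H oxidation over phenol oxidation) and a stop at the dihydrobenzofuran stage. Only the C2 methylene is para to a methoxy group, ring A is the poorer donor because of the conjugated acrylate, the primary alcohol could only close a four-membered ring, and 1.05 equivalents of DDQ at 0 °C in dry solvent leave no oxidant to dehydrogenate 14 to the benzofuran.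

Step 9
Reactants: 14 methyl (E)-3-[(2R,3S)-7-(benzyloxy)-2-(3,4-dimethoxyphenyl)-3-(hydroxymethyl)-2,3-dihydrobenzofuran-5-yl]acrylate
Product: 15 methyl (E)-3-[(2R,3S)-2-(3,4-dimethoxyphenyl)-7-hydroxy-3-(hydroxymethyl)-2,3-dihydrobenzofuran-5-yl]acrylate
Conditions: BCl3 (3 equiv), C6HMe5 (4 equiv), CH2Cl2, −78 °C; then CHCl3/MeOH, −78 °C
Reagents that add atoms: none
Why: Lewis-acid cleavage of the aryl benzyl ether, helped by chelation of boron between O7 and O1; the benzyl cation is removed by Friedel–Crafts alkylation of pentamethylbenzene. No hydrogen is used, so the cinnamate survives, and at −78 °C the methyl ethers and the ester should stay intact.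

Step 10
Reactants: 15 methyl (E)-3-[(2R,3S)-2-(3,4-dimethoxyphenyl)-7-hydroxy-3-(hydroxymethyl)-2,3-dihydrobenzofuran-5-yl]acrylate
Product: 16 (E)-3-[(2R,3S)-2-(3,4-dimethoxyphenyl)-7-hydroxy-3-(hydroxymethyl)-2,3-dihydrobenzofuran-5-yl]acrylic acid
Conditions: LiOH·H2O (5 equiv), THF/MeOH/H2O (degassed), rt; then HCl (1 M aq) to pH 3
Reagents that add atoms: lithium hydroxide, [Li+].[OH-]
Why: Saponification of the methyl ester by acyl–oxygen cleavage; neither stereocentre is alpha to a carbonyl and hydroxide does not isomerise the E alkene, so only the ester should change.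

## Compound list

1 | 2-(benzyloxy)phenol | Oc1ccccc1OCc1ccccc1 | starting material
2 | 2-(benzyloxy)-4-bromophenol | Oc1ccc(Br)cc1OCc1ccccc1 | intermediate
3 | glyoxylic acid | O=CC(=O)O | starting material
4 | 2-[3-(benzyloxy)-5-bromo-2-hydroxyphenyl]-2-hydroxyacetic acid (racemic) | OC(C(=O)O)c1cc(Br)cc(OCc2ccccc2)c1O | intermediate
5 | 2-[3-(benzyloxy)-5-bromo-2-hydroxyphenyl]acetic acid | OC(=O)Cc1cc(Br)cc(OCc2ccccc2)c1O | intermediate
6 | 7-(benzyloxy)-5-bromobenzofuran-2(3H)-one | O=C1Cc2cc(Br)cc(OCc3ccccc3)c2O1 | intermediate
7 | 3,4-dimethoxybenzaldehyde | COc1ccc(C=O)cc1OC | starting material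
8 | (E)-7-(benzyloxy)-5-bromo-3-(3,4-dimethoxybenzylidene)benzofuran-2(3H)-one | COc1ccc(/C=C2/C(=O)Oc3c(OCc4ccccc4)cc(Br)cc32)cc1OC | intermediate
9 | (E)-2-[3-(benzyloxy)-5-bromo-2-hydroxyphenyl]-3-(3,4-dimethoxyphenyl)acrylic acid | COc1ccc(/C=C(/C(=O)O)c2cc(Br)cc(OCc3ccccc3)c2O)cc1OC | intermediate
10 | (2S)-2-[3-(benzyloxy)-5-bromo-2-hydroxyphenyl]-3-(3,4-dimethoxyphenyl)propanoic acid | COc1ccc(C[C@H](C(=O)O)c2cc(Br)cc(OCc3ccccc3)c2O)cc1OC | intermediate
11 | 2-(benzyloxy)-4-bromo-6-[(2S)-1-(3,4-dimethoxyphenyl)-3-hydroxypropan-2-yl]phenol | COc1ccc(C[C@H](CO)c2cc(Br)cc(OCc3ccccc3)c2O)cc1OC | intermediate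
12 | methyl acrylate | C=CC(=O)OC | starting material
13 | methyl (E)-3-{3-(benzyloxy)-5-[(2S)-1-(3,4-dimethoxyphenyl)-3-hydroxypropan-2-yl]-4-hydroxyphenyl}acrylate | COC(=O)/C=C/c1cc(OCc2ccccc2)c(O)c(c1)[C@H](Cc1ccc(OC)c(OC)c1)CO | intermediate
14 | methyl (E)-3-[(2R,3S)-7-(benzyloxy)-2-(3,4-dimethoxyphenyl)-3-(hydroxymethyl)-2,3-dihydrobenzofuran-5-yl]acrylate | COc1ccc([C@@H]2Oc3c(OCc4ccccc4)cc(/C=C/C(=O)OC)cc3[C@H]2CO)cc1OC | intermediate
15 | methyl (E)-3-[(2R,3S)-2-(3,4-dimethoxyphenyl)-7-hydroxy-3-(hydroxymethyl)-2,3-dihydrobenzofuran-5-yl]acrylate | COc1ccc([C@@H]2Oc3c(O)cc(/C=C/C(=O)OC)cc3[C@H]2CO)cc1OC | intermediate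
16 | (E)-3-[(2R,3S)-2-(3,4-dimethoxyphenyl)-7-hydroxy-3-(hydroxymethyl)-2,3-dihydrobenzofuran-5-yl]acrylic acid | COc1ccc([C@@H]2Oc3c(O)cc(/C=C/C(=O)O)cc3[C@H]2CO)cc1OC | target

## Step count and least certain steps

Total step count: 10. Longest linear sequence: 10 steps (1 to 16); 3, 7 and 12 enter as purchased reagents.

Step 8 (key step). The most likely failure is oxidation at the wrong site. Hydride loss from the C3 methine (ortho to the free phenol, passing through an ortho-quinone methide), a 1,2-hydride shift after ionisation at C2, or oxidation of the phenol itself would planarise C3 and erase its configuration. Excess oxidant would dehydrogenate the product to the benzofuran. The fallback masks the phenol during the C–H oxidation and closes the ring afterwards by acid. It sets out from 13: acetylation of both hydroxyls (Ac2O, pyridine) should give methyl (E)-3-{4-acetoxy-3-(benzyloxy)-5-[(2S)-1-acetoxy-3-(3,4-dimethoxyphenyl)propan-2-yl]phenyl}acrylate F1. DDQ in acetic acid should then acetoxylate the ring B methylene, the only C–H para to a methoxy group on a molecule without a free phenol, to give methyl (E)-3-{4-acetoxy-3-(benzyloxy)-5-[(2S)-1,3-diacetoxy-1-(3,4-dimethoxyphenyl)propan-2-yl]phenyl}acrylate F2 as a mixture of epimers at the new carbinol carbon. Methanolysis (K2CO3, MeOH) should free methyl (E)-3-{3-(benzyloxy)-5-[(2S)-1-(3,4-dimethoxyphenyl)-1,3-dihydroxypropan-2-yl]-4-hydroxyphenyl}acrylate F3. Catalytic TsOH in CH2Cl2 should ionise the benzylic alcohol and let O1 close the trans ring by an SN1 etherification, which returns to the route at 14.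

Step 5. The risk is poor facial selectivity or slow turnover: the alpha-aryl group is 2,6-disubstituted and its free ortho hydroxyl can compete with the carboxylate for the metal. The fallback replaces catalysis by resolution. It sets out from 9: hydrogenation with the achiral catalyst [Rh(cod)(dppb)]BF4 under H2 in MeOH should give racemic 2-[3-(benzyloxy)-5-bromo-2-hydroxyphenyl]-3-(3,4-dimethoxyphenyl)propanoic acid F4, which is separated by preparative chromatography on a chiral stationary phase; the S enantiomer is 10, where the route is rejoined.

Step 3. The risk is lactonisation running ahead of ionisation: once O1 is acylated the benzylic cation loses its ortho oxygen donor and the silane reduction stalls. Slow acidolysis of the benzyl ether in TFA is a second risk. The fallback uses electron transfer in place of a cation. It sets out from 4: Ac2O and pyridine at 60 °C should lactonise and acetylate to 7-(benzyloxy)-5-bromo-2-oxo-2,3-dihydrobenzofuran-3-yl acetate F5, and SmI2 in THF/MeOH at −78 °C should cleave the alpha-acetoxy C–O bond by single-electron reduction of the lactone carbonyl, which returns to the route at 6.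

Step 9. The risk is ionisation of the O1–C2 bond by the Lewis acid, which regenerates the cation of the key step and could lead to elimination towards C3 or to capture by the scavenger; ring B could also lose a methyl group if the mixture warms. The fallback moves the debenzylation in front of the ring closure. It sets out from 13, which has no benzylic ether yet: BCl3 and C6HMe5 at −78 °C should give methyl (E)-3-{5-[(2S)-1-(3,4-dimethoxyphenyl)-3-hydroxypropan-2-yl]-3,4-dihydroxyphenyl}acrylate F6. TBSCl (2.1 equiv) and imidazole in DMF at 0 °C should silylate the primary alcohol and the less hindered O7, leaving the O1 hydroxyl (flanked by two ortho substituents) free, to give methyl (E)-3-{3-[(tert-butyldimethylsilyl)oxy]-5-[(2S)-1-[(tert-butyldimethylsilyl)oxy]-3-(3,4-dimethoxyphenyl)propan-2-yl]-4-hydroxyphenyl}acrylate F7. DDQ under the conditions of step 8 should close the ring to methyl (E)-3-[(2R,3S)-7-[(tert-butyldimethylsilyl)oxy]-3-{[(tert-butyldimethylsilyl)oxy]methyl}-2-(3,4-dimethoxyphenyl)-2,3-dihydrobenzofuran-5-yl]acrylate F8. TBAF buffered with AcOH in THF should remove both silyl groups and return to the route at 15.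

Step 2. The risk is incomplete conversion: the bromine lowers the nucleophilicity of the phenolate while glyoxylate is consumed by the Cannizzaro reaction in base. The fallback uses chelation in an aprotic medium. It sets out from 2: EtMgBr (1 equiv) in toluene should give the aryloxymagnesium bromide, which directs ethyl glyoxylate to the ortho carbon to give ethyl 2-[3-(benzyloxy)-5-bromo-2-hydroxyphenyl]-2-hydroxyacetate F9; LiOH in THF/H2O then returns to the route at 4.

## Further compounds

F1 | step 8 | methyl (E)-3-{4-acetoxy-3-(benzyloxy)-5-[(2S)-1-acetoxy-3-(3,4-dimethoxyphenyl)propan-2-yl]phenyl}acrylate | COC(=O)/C=C/c1cc(OCc2ccccc2)c(OC(C)=O)c(c1)[C@H](Cc1ccc(OC)c(OC)c1)COC(C)=O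
F2 | step 8 | methyl (E)-3-{4-acetoxy-3-(benzyloxy)-5-[(2S)-1,3-diacetoxy-1-(3,4-dimethoxyphenyl)propan-2-yl]phenyl}acrylate (epimers at C1 of the chain) | COC(=O)/C=C/c1cc(OCc2ccccc2)c(OC(C)=O)c(c1)[C@H](C(OC(C)=O)c1ccc(OC)c(OC)c1)COC(C)=O
F3 | step 8 | methyl (E)-3-{3-(benzyloxy)-5-[(2S)-1-(3,4-dimethoxyphenyl)-1,3-dihydroxypropan-2-yl]-4-hydroxyphenyl}acrylate (epimers at C1 of the chain) | COC(=O)/C=C/c1cc(OCc2ccccc2)c(O)c(c1)[C@H](C(O)c1ccc(OC)c(OC)c1)CO
F4 | step 5 | 2-[3-(benzyloxy)-5-bromo-2-hydroxyphenyl]-3-(3,4-dimethoxyphenyl)propanoic acid (racemic) | COc1ccc(CC(C(=O)O)c2cc(Br)cc(OCc3ccccc3)c2O)cc1OC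
F5 | step 3 | 7-(benzyloxy)-5-bromo-2-oxo-2,3-dihydrobenzofuran-3-yl acetate (racemic) | CC(=O)OC1C(=O)Oc2c(OCc3ccccc3)cc(Br)cc21
F6 | step 9 | methyl (E)-3-{5-[(2S)-1-(3,4-dimethoxyphenyl)-3-hydroxypropan-2-yl]-3,4-dihydroxyphenyl}acrylate | COC(=O)/C=C/c1cc(O)c(O)c(c1)[C@H](Cc1ccc(OC)c(OC)c1)CO
F7 | step 9 | methyl (E)-3-{3-[(tert-butyldimethylsilyl)oxy]-5-[(2S)-1-[(tert-butyldimethylsilyl)oxy]-3-(3,4-dimethoxyphenyl)propan-2-yl]-4-hydroxyphenyl}acrylate | COC(=O)/C=C/c1cc(O[Si](C)(C)C(C)(C)C)c(O)c(c1)[C@H](Cc1ccc(OC)c(OC)c1)CO[Si](C)(C)C(C)(C)C
F8 | step 9 | methyl (E)-3-[(2R,3S)-7-[(tert-butyldimethylsilyl)oxy]-3-{[(tert-butyldimethylsilyl)oxy]methyl}-2-(3,4-dimethoxyphenyl)-2,3-dihydrobenzofuran-5-yl]acrylate | COc1ccc([C@@H]2Oc3c(O[Si](C)(C)C(C)(C)C)cc(/C=C/C(=O)OC)cc3[C@H]2CO[Si](C)(C)C(C)(C)C)cc1OC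
F9 | step 2 | ethyl 2-[3-(benzyloxy)-5-bromo-2-hydroxyphenyl]-2-hydroxyacetate (racemic) | CCOC(=O)C(O)c1cc(Br)cc(OCc2ccccc2)c1O
A1 | alternative 1 | methyl (2R,3S)-3-(benzyloxymethyl)-7-bromo-2-(3,4-dimethoxyphenyl)-2,3-dihydrobenzofuran-5-carboxylate | COc1ccc([C@@H]2Oc3c(Br)cc(C(=O)OC)cc3[C@H]2COCc2ccccc2)cc1OC
A2 | alternative 1 | (4S,5R)-4-[(benzyloxy)methyl]-5-(3,4-dimethoxyphenyl)dihydrofuran-2(3H)-one | COc1ccc([C@@H]2OC(=O)C[C@H]2COCc2ccccc2)cc1OC
A3 | alternative 1 | tert-butyl{[(4S,5R)-4-[(benzyloxy)methyl]-5-(3,4-dimethoxyphenyl)-4,5-dihydrofuran-2-yl]oxy}dimethylsilane | COc1ccc([C@@H]2OC(O[Si](C)(C)C(C)(C)C)=C[C@H]2COCc2ccccc2)cc1OC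
A4 | alternative 1 | methyl 3-bromocoumalate (methyl 3-bromo-2-oxo-2H-pyran-5-carboxylate) | COC(=O)C1=COC(=O)C(Br)=C1
A5 | alternative 2 | (2R,3S)-3-[(tert-butyldimethylsilyloxy)methyl]-2-(3,4-dimethoxyphenyl)-2,3-dihydrobenzofuran-7-ol | COc1ccc([C@@H]2Oc3c(O)cccc3[C@H]2CO[Si](C)(C)C(C)(C)C)cc1OC
A6 | alternative 2 | (1R,2S)-2-(3-bromo-2-fluorophenyl)-3-[(tert-butyldimethylsilyl)oxy]-1-(3,4-dimethoxyphenyl)propan-1-ol | COc1ccc([C@H](O)[C@H](CO[Si](C)(C)C(C)(C)C)c2cccc(Br)c2F)cc1OC
A7 | alternative 3 | methyl (2R,3R)-trans-5-bromo-2-(3,4-dimethoxyphenyl)-7-(methoxymethoxy)-2,3-dihydrobenzofuran-3-carboxylate | COc1ccc([C@@H]2Oc3c(OCOC)cc(Br)cc3[C@H]2C(=O)OC)cc1OC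
A8 | alternative 3 | methyl 2-[5-bromo-2-[(3,4-dimethoxybenzyl)oxy]-3-(methoxymethoxy)phenyl]-2-diazoacetate | COC(=O)C(=[N+]=[N-])c1cc(Br)cc(OCOC)c1OCc1ccc(OC)c(OC)c1
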